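Each quenched substrate costs one starting material and one protic impurity, whatever the rates.

    starting material ⇌ target (K1 = 1.5, k1 = 4.4 × 10⁻⁵ s⁻¹)
    starting material + protic impurity → quenched substrate (k2 = 0.023 L mol⁻¹ s⁻¹)
    target ⇌ isomer of the product (K3 = 2.1, k3 = 1.3 × 10⁻⁵ s⁻¹)

| flask | starting material | protic impurity | time |
|---|---|---|---|
| Friday's | 20 mM | 10.0 mM | 6.0 h |
| Saturday's | 20 mM | 12.0 mM | 6.0 h |
| Tuesday's | 20 mM | 14.0 mM | 6.0 h |

* which of the two there is more of at the end, Friday's (isomer of the product / target)
* which of the two there is more of at the end, Saturday's (isomer of the product / target)
* which of the two there is more of at the end, Tuesday's (isomer of the product / target)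
* target at the end, in percent of the starting material charged, Friday's
* target at the end, in percent of the starting material charged, Saturday's
* target at the end, in percent of the starting material charged, Tuesday's

Two chemists argue over Tuesday's flask. The racer looks for the concentration that sets the order of the rate. With protic impurity held at its charge, the quench is pseudo-first-order and runs 7.32 times as fast as the forward step to target. So she calls 88.0% the quench demand, the part of the charged starting material that the quench takes if protic impurity stays at its charge.

The counter subtracts. On Tuesday's that demand is 17.6 mM, more than the 14.0 mM of protic impurity charged. Protic impurity is therefore the limiting reagent on Tuesday's, and he stops the quench at its charge, 70.0% of the starting material.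

I side with him and reckon on. What stays unquenched relaxes through step 1, both ways together, at 0.264 h⁻¹. In 6.0 h it covers 79.5% of the way to equilibrium, where target holds 60.0% of it. That gives target 23.8% on Friday's, 19.1% on Saturday's and 14.3% on Tuesday's. Over the same time, the forward step to isomer of the product turns about 0.281 of the standing target, so I expect target ahead on Friday's, target on Saturday's and target on Tuesday's.

The forecast takes the counter's side with figures of its own: 22.2%, 18.6% and 15%, with target, target and target ahead. Its ground is that the impurity “eats 10–14 mM of substrate in the first few hours”.

The flask gives 22.6%, 19.2% and 16.2%, with target, target and target ahead. On Tuesday's, half of the quench turnover is done by 0.503 h, against a half-life of 4.4 h for starting material by the forward step alone. Tuesday's quenched substrate ends at 66.3%, below the counter's ceiling, with 5.3% of the protic impurity left.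

The racer's ground is the neighbour with 8.0 mM of starting material and Tuesday's 14.0 mM of protic impurity. The same demand there is 7.04 mM, less than that charge, so she expects 88.0% quenched. The neighbour gives 87.3% quenched substrate and target 8.30%, but its protic impurity does not stay at its charge as her demand supposes: 50% of it is left.

The rate constants are assumed, and the outcome is calculated.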